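## Structural features

The target consists of two (2R,3S)-flavan-3-ol ((+)-catechin) units: the upper unit has the phloroglucinol-type ring A, the dihydropyran ring C and the catechol ring B, and the lower unit has the corresponding rings D, F and E. The units are joined by a single biaryl bond from C6' of ring B (ortho to C1', which carries C2 of ring C) to C8 of ring D (between O1 and the 7-hydroxyl group of the lower unit). Each pyran ring holds two adjacent stereocentres, C2 (aryl) and C3 (hydroxyl), in the trans relation, which gives four stereocentres in two separate pairs, and the biaryl axis has three ortho substituents and is not defined in the SMILES. Ten free hydroxyl groups, among them two catechols and two phloroglucinol-type rings, make the compound sensitive to air, to base (epimerisation at C2 by opening of the pyran ring) and to electrophiles, so it can only be unmasked in the last step. The real difficulty is the hindered C6'–C8 bond and its site selectivity at both ends: ring D offers C6 and C8, ring B offers C2', C5' and C6', and in an intact unit rings A and D should react with electrophiles and oxidants long before ring B. The key step exploits the substitution pattern of ring B: its two carbon substituents stand on the adjacent atoms C1' and C6' and its two oxygen atoms on C3' and C4', so that ring B without these two C–C bonds is a 4,5-dioxygenated benzyne with a mirror plane through the midpoints of C1'–C6' and C3'–C4'. Both bonds can therefore be made in one vicinal difunctionalisation in which no regiochemical question exists on ring B. In one sentence, ring B is inserted as 17 between the C8 carbanion of the intact lower unit 15 and the formyl carbon of the open-chain aldehyde 14, which does not describe a coupling of two flavan-3-ol units.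

## Logic of the disconnections

**22 back to 21.** Cut: seven O–CH2Ph bonds (O3' and O4' of ring B, O5 and O7 of ring D, O3 of ring F, O3' and O4' of ring E). The free polyphenol tolerates neither organolithium reagents nor chromatography in air, whereas benzyl groups leave under neutral reductive conditions. The skeleton is not simplified, but all earlier compounds become robust. The forward step must spare the two benzylic C2–O1 bonds.

**21 back to 20.** Cut: O1–C2 of ring C. Retrosynthetically, four O–CH2OMe groups are placed on the three oxygens of ring A and on O3. C2 is benzylic and para to O4', so it ionises easily and can be closed by an oxygen of ring A. This opens ring C and removes the C2 stereocentre from the plan, because both C2 epimers of 20 serve. Ring A becomes locally symmetric, with two equivalent ortho oxygens. The forward step must capture the cation trans to O3 under control by C3 alone.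

**20 back to 4, 6 and 14 (through 15, 16, 17, 18 and 19).** Cut: C8 (ring D)–C6' (ring B) and C1' (ring B)–C2. Both bonds end on adjacent atoms of ring B, and removing both leaves 17, whose two reactive carbons are equivalent. The largest compound of the route falls into three pieces: the complete lower unit, an achiral benzene, and a small aldehyde with one stereocentre. The site problem on ring B vanishes, and the one on ring D is reduced to placing a bromine. In the forward step, 15 must add to 17 faster than 16 does, 18 must be available as a discrete nucleophile (secured through 19), and 18 must add to 14 without enolising it.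

**4 back to 1 (through 3 and 2).** Cut: C8–Br and five O–CH2Ph bonds. C2 and C3 of the lower unit are bought with 1, and all of rings D, E and F comes from one starting material. The forward steps need monobromination at C8 and not at C6, and must leave no acidic proton in 4.

**6 back to 5.** Cut: two O–CH2Ph bonds. The vicinal dibromide is the latent triple bond, and it is already present in 5. The forward step is only a clean double etherification.

**14 back to 8 and 9 (through 13, 12, 11 and 10).** Cut: C4–C4a, followed by adjustment of the oxidation level at the carbon that becomes C2 and protection of O3. The cut joins a symmetric arene to a three-carbon piece that already holds C3 in the S configuration. No asymmetric reaction is needed for the upper unit. The forward step must open the epoxide of 9 only at its CH2 group and leave the ester intact.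

**8 back to 7.** Cut: three O–CH2OMe bonds. The acetals direct the lithiation, survive all basic steps, and leave in the same acid that closes ring C. The forward step needs complete O-alkylation.

## Other disconnections considered

Alternative 1: This is the cut that comes to mind first, the C6'–C8 bond between two intact, fully protected flavan-3-ol units. The forward key step is a Suzuki–Miyaura coupling of the ring-B bromide A1 with the ring-D pinacol boronate A2 to give the deca-O-benzyl dimer A3.
- In a protected unit, ring A is much more electron-rich than ring B. Electrophilic halogenation is therefore expected to consume C8 and C6 before C6', and A1 would need blocking and unblocking of both positions.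
- A2 belongs to the 2,6-dialkoxyarylboron class, which is the most prone to protodeboronation under basic coupling conditions.
- The transmetalation must build a tri-ortho-substituted axis between two very large partners, so decomposition should compete with coupling.
- The step forms one bond only, and both partners need multistep preparation. The chosen plan forms two bonds and has no regiochemical task on ring B.

Alternative 2: The same bond is cut in the oxidative, biomimetic sense. In the forward key step, 1 is oxidised to its ring-B ortho-quinone A4 and ring A of a second molecule of 1 adds to it in conjugate fashion.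
- On paper this is the shortest plan, but nothing in the substrates directs it.
- The nucleophile offers C6, C8 and several phenolic oxygens, and the quinone can accept at C2', C5' and C6'.
- The newly formed catechol should be oxidised more easily than 1. Further oxidation, intramolecular trapping and oligomerisation are therefore to be expected.
- It cannot be defended as a route to one defined isomer.

Alternative 3: The C6'–C8 bond is cut within a temporary ester bridge from O7 of ring D to the carbon that becomes C2. The forward key step is an intramolecular palladium-catalysed direct arylation of the 2-bromobenzoate A5 to the six-membered biaryl lactone A6, followed by opening of the bridge.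
- The tether answers the steric problem. However, O7 lies between C6 and C8, so closure can occur at either carbon.
- A5 needs one free 7-hydroxyl group among the four phenols of 1, which costs several differentiation steps.
- After the bridge is opened, C2 is an electrophilic carbon on the biaryl. Ring A, C4 and C3 then have to be added, and both C2 and C3 have to be created by later asymmetric steps.
- The plan is clearly longer than the chosen one, which buys C3 and sets C2 in the ring closure.

Key step: step 9

Remark: the SMILES defines no configuration for the C6'–C8 axis. It is assumed that this axis need not be controlled and that the target is the compound as it equilibrates at room temperature.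

## Route

Step 1
Reactants: 1 (+)-catechin
Product: 2 5,7,3',4'-tetra-O-benzyl-(+)-catechin
Conditions: BnBr (4.4 equiv), K2CO3, DMF, 0 °C to rt, N2
Reagents that add atoms: benzyl bromide, BrCc1ccccc1
Why: Williamson ether synthesis on the four phenols. K2CO3 does not deprotonate the secondary 3-hydroxyl group, which stays free, and the mild base leaves C2 and C3 untouched.

Step 2
Reactants: 2 5,7,3',4'-tetra-O-benzyl-(+)-catechin
Product: 3 8-bromo-5,7,3',4'-tetra-O-benzyl-(+)-catechin
Conditions: NBS (1.0 equiv), CH2Cl2, −78 °C to rt
Reagents that add atoms: N-bromosuccinimide, O=C1CCC(=O)N1Br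
Why: Electrophilic aromatic bromination, in which ring D with three oxygen donors reacts far ahead of ring E. Within ring D, C8 (ortho to the conformationally locked O1 and to 7-OBn, para to 5-OBn) is the established first site of attack in 5,7-di-O-benzylflavan-3-ols when one equivalent is used at low temperature.

Step 3
Reactants: 3 8-bromo-5,7,3',4'-tetra-O-benzyl-(+)-catechin
Product: 4 8-bromo-3,5,7,3',4'-penta-O-benzyl-(+)-catechin
Conditions: NaH, BnBr, DMF, 0 °C to rt
Reagents that add atoms: benzyl bromide, BrCc1ccccc1
Why: Williamson ether synthesis on the sodium alkoxide removes the only acidic proton before the organolithium chemistry. No phenoxide is present that could open ring F, so C2 and C3 are not at risk.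

Step 4
Reactants: 5 4,5-dibromobenzene-1,2-diol
Product: 6 1,2-bis(benzyloxy)-4,5-dibromobenzene
Conditions: BnBr (2.2 equiv), K2CO3, DMF, rt
Reagents that add atoms: benzyl bromide, BrCc1ccccc1
Why: Williamson ether synthesis on both phenols. The aryl bromides are inert to these conditions.

Step 5
Reactants: 7 phloroglucinol
Product: 8 1,3,5-tris(methoxymethoxy)benzene
Conditions: NaH (3.6 equiv), MOMCl (3.6 equiv), DMF, 0 °C to rt
Reagents that add atoms: chloromethyl methyl ether, COCCl
Why: O-alkylation of the phenoxides with a hard, very reactive electrophile gives the tris-acetal. The MOM groups direct the lithiation of step 6, survive all basic steps and leave in the acid of step 10.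

Step 6
Reactants: 8 1,3,5-tris(methoxymethoxy)benzene, 9 methyl (2S)-oxirane-2-carboxylate (methyl (S)-glycidate)
Product: 12 methyl (2S)-2-hydroxy-3-[2,4,6-tris(methoxymethoxy)phenyl]propanoate, via 2,4,6-tris(methoxymethoxy)phenyllithium 10 (not isolated), via 2,4,6-tris(methoxymethoxy)phenylmagnesium bromide 11 (not isolated)
Conditions: n-BuLi, THF, 0 °C; MgBr2 (Et2O solution), 0 °C; CuBr·SMe2 (10 mol %), −40 °C; 9, −40 to −20 °C; aq NH4Cl
Reagents that add atoms: none
Why: Directed ortho-lithiation at a CH flanked by two OMOM groups (all three CH are equivalent) and transmetalation are followed by copper-catalysed SN2 opening of the epoxide at its CH2 group, the known reaction of aryl Grignard reagents with glycidic esters. The stereocentre of 9 is not touched and becomes C3 (S) of the upper unit.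

Step 7
Reactants: 12 methyl (2S)-2-hydroxy-3-[2,4,6-tris(methoxymethoxy)phenyl]propanoate
Product: 13 methyl (2S)-2-(methoxymethoxy)-3-[2,4,6-tris(methoxymethoxy)phenyl]propanoate
Conditions: MOMCl, i-Pr2NEt, CH2Cl2, 0 °C to rt
Reagents that add atoms: chloromethyl methyl ether, COCCl
Why: Acetal protection of the secondary alcohol with an amine base that is too weak to enolise the ester, so the S centre is kept.

Step 8
Reactants: 13 methyl (2S)-2-(methoxymethoxy)-3-[2,4,6-tris(methoxymethoxy)phenyl]propanoate
Product: 14 (2S)-2-(methoxymethoxy)-3-[2,4,6-tris(methoxymethoxy)phenyl]propanal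
Conditions: i-Bu2AlH (1.1 equiv), toluene, −78 °C; aq potassium sodium tartrate
Reagents that add atoms: none
Why: Partial reduction of an α-alkoxy ester, in which the aluminium hemiacetal is held by chelation to the α-oxygen at −78 °C and collapses to the aldehyde only on work-up. 14 should be used at once without chromatography to avoid epimerisation.

Step 9
Reactants: 4 8-bromo-3,5,7,3',4'-penta-O-benzyl-(+)-catechin, 6 1,2-bis(benzyloxy)-4,5-dibromobenzene, 14 (2S)-2-(methoxymethoxy)-3-[2,4,6-tris(methoxymethoxy)phenyl]propanal
Product: 20 (1RS,2S)-1-{4,5-bis(benzyloxy)-2-[(2R,3S)-3,5,7-tris(benzyloxy)-2-[3,4-bis(benzyloxy)phenyl]chroman-8-yl]phenyl}-2-(methoxymethoxy)-3-[2,4,6-tris(methoxymethoxy)phenyl]propan-1-ol, via 8-lithio-penta-O-benzylcatechin 15 (not isolated), via 2-bromo-4,5-bis(benzyloxy)phenyllithium 16 (not isolated), via 4,5-bis(benzyloxy)benzyne 17 (not isolated), via 2-lithiobiaryl 18 (not isolated), via 2-bromobiaryl 19 (not isolated)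
Conditions: 4, n-BuLi (1.0 equiv), THF, −78 °C; 6 (1.0 equiv) in THF by syringe pump, −78 °C; n-BuLi (1.05 equiv), −78 °C; 14 in THF, −78 °C; aq NH4Cl
Reagents that add atoms: none
Why: Bromine–lithium exchange turns 4 into 15, a little of which exchanges with 6 to give 16, and 16 loses LiBr already at −78 °C to give 17. Carbanion C8 of 15 adds to the strained triple bond of 17 (C8–C6' bond), and the resulting 18, which lacks the two stabilising ortho oxygens of 15 and is the stronger base, takes bromine from the next molecule of 6, so that 19 forms, 16 is regenerated and a chain with the net equation 15 + 6 = 19 + LiBr runs. The second portion of n-BuLi converts 19 back into 18, which adds to the formyl group of 14 (C1'–C2 bond). The closest known reaction type is the one-pot sequence of benzyne carbolithiation by a 2,6-dialkoxyphenyllithium, halogen transfer, renewed lithiation and capture by an electrophile that is used to make dialkylbiarylphosphine ligands. No ring is closed in this step. Site selectivity on ring B needs no control because the two carbons of the triple bond of 17 are related by a mirror plane, and site selectivity on ring D (C8 and not C6) is stored in the bromine of 4. The only new stereocentre, the carbinol carbon C2, is weakly biased by the α-alkoxy centre (Felkin–Anh against lithium chelate) and may form as a mixture, since step 10 erases it, while C3 is kept because 1,2-addition of an aryllithium at −78 °C outruns enolisation. Slow addition of 6 keeps 16 and 17 dilute relative to 15 and so holds back self-trapping of the aryne.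

Step 10
Reactants: 20 open-chain carbinol (both C1 epimers)
Product: 21 (2R,3S)-2-{4,5-bis(benzyloxy)-2-[(2R,3S)-3,5,7-tris(benzyloxy)-2-[3,4-bis(benzyloxy)phenyl]chroman-8-yl]phenyl}chroman-3,5,7-triol
Conditions: HCl (3 M in MeOH)–THF 1:1, 45 °C, 0.01 M
Reagents that add atoms: none
Why: Acidic methanolysis removes the four MOM acetals, and either carbinol epimer ionises to the same C2 cation, stabilised by the para 4'-benzyloxy group, which is captured 6-exo-trig by one of the two equivalent ortho hydroxyl groups of ring A. With C3–H in the plane of the cation (minimum allylic 1,3-strain) the tethered phenol attacks anti to O3, so both epimers should converge on the 2,3-trans (2R,3S) ring C. This is the acid-catalysed cyclisation of 1-aryl-3-(2-hydroxyaryl)propane-1,2-diols known from flavan-3-ol synthesis, and the benzyl ethers and rings D, E and F are inert to it.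

Step 11
Reactants: 21 hepta-O-benzyl dimer
Product: 22 (+)-catechin-(6'→8)-(+)-catechin, the target
Conditions: H2 (1 atm), Pd(OH)2/C, THF–MeOH–H2O, rt; filtration under Ar, lyophilisation
Reagents that add atoms: none
Why: Hydrogenolysis of seven benzyl ethers under neutral conditions, the standard last step for benzylated flavan-3-ol oligomers. No stereocentre is touched, and the cyclic benzylic C2–O1 bonds are cleaved much more slowly than the O-benzyl groups.

## Compound list

1 | (+)-catechin, (2R,3S)-2-(3,4-dihydroxyphenyl)chroman-3,5,7-triol | Oc1cc(O)c2c(c1)O[C@H](c1ccc(O)c(O)c1)[C@@H](O)C2 | starting material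
2 | (2R,3S)-5,7-bis(benzyloxy)-2-[3,4-bis(benzyloxy)phenyl]chroman-3-ol | C(c1ccccc1)Oc1cc(OCc3ccccc3)c2c(c1)O[C@H](c1ccc(OCc3ccccc3)c(OCc3ccccc3)c1)[C@@H](O)C2 | intermediate
3 | (2R,3S)-8-bromo-5,7-bis(benzyloxy)-2-[3,4-bis(benzyloxy)phenyl]chroman-3-ol | Brc1c(OCc3ccccc3)cc(OCc3ccccc3)c2c1O[C@H](c1ccc(OCc3ccccc3)c(OCc3ccccc3)c1)[C@@H](O)C2 | intermediate
4 | (2R,3S)-8-bromo-3,5,7-tris(benzyloxy)-2-[3,4-bis(benzyloxy)phenyl]chroman | Brc1c(OCc3ccccc3)cc(OCc3ccccc3)c2c1O[C@H](c1ccc(OCc3ccccc3)c(OCc3ccccc3)c1)[C@@H](OCc1ccccc1)C2 | intermediate
5 | 4,5-dibromobenzene-1,2-diol | Oc1cc(Br)c(Br)cc1O | starting material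
6 | 1,2-bis(benzyloxy)-4,5-dibromobenzene | Brc1cc(OCc2ccccc2)c(OCc2ccccc2)cc1Br | intermediate
7 | phloroglucinol, benzene-1,3,5-triol | Oc1cc(O)cc(O)c1 | starting material
8 | 1,3,5-tris(methoxymethoxy)benzene | COCOc1cc(OCOC)cc(OCOC)c1 | intermediate
9 | methyl (2S)-oxirane-2-carboxylate | COC(=O)[C@@H]1CO1 | starting material
10 | 2,4,6-tris(methoxymethoxy)phenyllithium | [Li]c1c(OCOC)cc(OCOC)cc1OCOC | intermediate
11 | 2,4,6-tris(methoxymethoxy)phenylmagnesium bromide | Br[Mg]c1c(OCOC)cc(OCOC)cc1OCOC | intermediate
12 | methyl (2S)-2-hydroxy-3-[2,4,6-tris(methoxymethoxy)phenyl]propanoate | COC(=O)[C@@H](O)Cc1c(OCOC)cc(OCOC)cc1OCOC | intermediate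
13 | methyl (2S)-2-(methoxymethoxy)-3-[2,4,6-tris(methoxymethoxy)phenyl]propanoate | COC(=O)[C@@H](OCOC)Cc1c(OCOC)cc(OCOC)cc1OCOC | intermediate
14 | (2S)-2-(methoxymethoxy)-3-[2,4,6-tris(methoxymethoxy)phenyl]propanal | O=C[C@@H](OCOC)Cc1c(OCOC)cc(OCOC)cc1OCOC | intermediate
15 | [(2R,3S)-3,5,7-tris(benzyloxy)-2-[3,4-bis(benzyloxy)phenyl]chroman-8-yl]lithium | [Li]c1c(OCc3ccccc3)cc(OCc3ccccc3)c2c1O[C@H](c1ccc(OCc3ccccc3)c(OCc3ccccc3)c1)[C@@H](OCc1ccccc1)C2 | intermediate
16 | 2-bromo-4,5-bis(benzyloxy)phenyllithium | [Li]c1cc(OCc2ccccc2)c(OCc2ccccc2)cc1Br | intermediate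
17 | 4,5-bis(benzyloxy)benzyne (1,2-didehydro-4,5-bis(benzyloxy)benzene) | C1#CC=C(OCc2ccccc2)C(OCc2ccccc2)=C1 | intermediate
18 | {4,5-bis(benzyloxy)-2-[(2R,3S)-3,5,7-tris(benzyloxy)-2-[3,4-bis(benzyloxy)phenyl]chroman-8-yl]phenyl}lithium | [Li]c1cc(OCc2ccccc2)c(OCc2ccccc2)cc1-c1c(OCc3ccccc3)cc(OCc3ccccc3)c2c1O[C@H](c1ccc(OCc3ccccc3)c(OCc3ccccc3)c1)[C@@H](OCc1ccccc1)C2 | intermediate
19 | (2R,3S)-8-[2-bromo-4,5-bis(benzyloxy)phenyl]-3,5,7-tris(benzyloxy)-2-[3,4-bis(benzyloxy)phenyl]chroman | Brc1cc(OCc2ccccc2)c(OCc2ccccc2)cc1-c1c(OCc3ccccc3)cc(OCc3ccccc3)c2c1O[C@H](c1ccc(OCc3ccccc3)c(OCc3ccccc3)c1)[C@@H](OCc1ccccc1)C2 | intermediate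
20 | (1RS,2S)-1-{4,5-bis(benzyloxy)-2-[(2R,3S)-3,5,7-tris(benzyloxy)-2-[3,4-bis(benzyloxy)phenyl]chroman-8-yl]phenyl}-2-(methoxymethoxy)-3-[2,4,6-tris(methoxymethoxy)phenyl]propan-1-ol | COCOc1cc(OCOC)c(C[C@H](OCOC)C(O)c2cc(OCc3ccccc3)c(OCc3ccccc3)cc2-c2c(OCc3ccccc3)cc(OCc3ccccc3)c3c2O[C@H](c2ccc(OCc4ccccc4)c(OCc4ccccc4)c2)[C@@H](OCc2ccccc2)C3)c(OCOC)c1 | intermediate
21 | (2R,3S)-2-{4,5-bis(benzyloxy)-2-[(2R,3S)-3,5,7-tris(benzyloxy)-2-[3,4-bis(benzyloxy)phenyl]chroman-8-yl]phenyl}chroman-3,5,7-triol | Oc1cc(O)c2c(c1)O[C@H](c1cc(OCc3ccccc3)c(OCc3ccccc3)cc1-c1c(OCc3ccccc3)cc(OCc3ccccc3)c3c1O[C@H](c1ccc(OCc4ccccc4)c(OCc4ccccc4)c1)[C@@H](OCc1ccccc1)C3)[C@@H](O)C2 | intermediate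
22 | (2R,3S)-2-{2-[(2R,3S)-2-(3,4-dihydroxyphenyl)-3,5,7-trihydroxychroman-8-yl]-4,5-dihydroxyphenyl}chroman-3,5,7-triol | Oc1cc(O)c2c(c1)O[C@H](c1cc(O)c(O)cc1-c1c(O)cc(O)c3c1O[C@H](c1ccc(O)c(O)c1)[C@@H](O)C3)[C@@H](O)C2 | target

## Step count and least certain steps

Total: 11 steps. The longest linear sequence is 7 steps (steps 5, 6, 7, 8, 9, 10, 11). The branch from 1 joins after 3 steps and the branch from 5 after 1 step.

**Step 9 (key step).** Three processes are the most likely to interfere.
- The chain may run inefficiently, with the aryne trapped by 16 or by itself instead of by the hindered 15.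
- A proton may be transferred from a benzylic OCH2 group to 15 or 18, followed by anionic rearrangement.
- The bulky 18 may enolise 14 instead of adding to it.

The fallback sets out from 4 and 6 and comes back at 19. Bromine–lithium exchange on 4 (n-BuLi, THF, −78 °C) and addition of ZnCl2 should give the arylzinc chloride F1. A Negishi coupling of F1 with an excess of 6 (Pd2(dba)3, RuPhos, THF, 60 °C) should stop after one C–C bond, because the remaining C–Br bond is then ortho to a very large aryl group. Isolated 19 is then lithiated and treated with 14 as in the second half of step 9 to give 20.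

**Step 10.** Three processes are the most likely to interfere.
- Facial selectivity in the capture of the C2 cation may be poor, which would close ring C in the cis sense.
- The nearby 7-benzyloxy oxygen of ring D may take part at the cation through a six-membered oxonium ion, with loss of benzyl.
- The freed, very nucleophilic ring A may be alkylated by the formaldehyde acetal that is released.

The fallback sets out from 20 and comes back at 21.
- Dess–Martin oxidation of both epimers should give the single aryl ketone F2.
- HCl in MeOH–THF should remove the MOM groups, after which ring C closes on the carbonyl group to the cyclic hemiketal F3 without any open-chain cation.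
- Ionic reduction (Et3SiH, BF3·OEt2, CH2Cl2–MeCN, −40 °C) should deliver hydride axially to the cyclic oxocarbenium ion with O3 pseudo-equatorial. This is the logic of C-aryl glycoside synthesis, and it places the aryl group equatorial and trans to O3.

**Step 6.** The arylmetal may add to the ester, MgBr2 may open the epoxide with bromide, and transfer of the di-ortho-substituted aryl group may be sluggish. The fallback sets out from 8 (through 10) and comes back at 14.
- 10 opens commercial (S)-benzyl glycidyl ether, which has no ester, under BF3·OEt2 promotion (THF, −78 °C) to give (2S)-1-(benzyloxy)-3-[2,4,6-tris(methoxymethoxy)phenyl]propan-2-ol F4.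
- MOMCl and i-Pr2NEt give the MOM ether F5.
- Hydrogenolysis (H2, Pd/C, EtOAc) gives the primary alcohol F6.
- Parikh–Doering oxidation (SO3·pyridine, DMSO, Et3N) gives 14.

**Step 11.** The hindered benzyl ethers next to the axis may be cleaved slowly. Prolonged exposure would then allow reductive opening of the benzylic C2–O1 bonds, and the product may be oxidised by air during isolation. The fallback sets out from 21 and comes back at 22. It is a non-reductive debenzylation with BCl3 and pentamethylbenzene as cation scavenger (CH2Cl2, −78 °C), followed by a methanol quench under argon. No new compound is made on this way (F0).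

## Further compounds

F1 | step 9 | [(2R,3S)-3,5,7-tris(benzyloxy)-2-[3,4-bis(benzyloxy)phenyl]chroman-8-yl]zinc chloride | Cl[Zn]c1c(OCc3ccccc3)cc(OCc3ccccc3)c2c1O[C@H](c1ccc(OCc3ccccc3)c(OCc3ccccc3)c1)[C@@H](OCc1ccccc1)C2
F2 | step 10 | (2S)-1-{4,5-bis(benzyloxy)-2-[(2R,3S)-3,5,7-tris(benzyloxy)-2-[3,4-bis(benzyloxy)phenyl]chroman-8-yl]phenyl}-2-(methoxymethoxy)-3-[2,4,6-tris(methoxymethoxy)phenyl]propan-1-one | COCOc1cc(OCOC)c(C[C@H](OCOC)C(=O)c2cc(OCc3ccccc3)c(OCc3ccccc3)cc2-c2c(OCc3ccccc3)cc(OCc3ccccc3)c3c2O[C@H](c2ccc(OCc4ccccc4)c(OCc4ccccc4)c2)[C@@H](OCc2ccccc2)C3)c(OCOC)c1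
F3 | step 10 | (3S)-2-{4,5-bis(benzyloxy)-2-[(2R,3S)-3,5,7-tris(benzyloxy)-2-[3,4-bis(benzyloxy)phenyl]chroman-8-yl]phenyl}chroman-2,3,5,7-tetrol (cyclic hemiketal, C2 undefined) | Oc1cc(O)c2c(c1)OC(O)(c1cc(OCc3ccccc3)c(OCc3ccccc3)cc1-c1c(OCc3ccccc3)cc(OCc3ccccc3)c3c1O[C@H](c1ccc(OCc4ccccc4)c(OCc4ccccc4)c1)[C@@H](OCc1ccccc1)C3)[C@@H](O)C2
F4 | step 6 | (2S)-1-(benzyloxy)-3-[2,4,6-tris(methoxymethoxy)phenyl]propan-2-ol | COCOc1cc(OCOC)c(C[C@H](O)COCc2ccccc2)c(OCOC)c1
F5 | step 6 | 2-[(2S)-3-(benzyloxy)-2-(methoxymethoxy)propyl]-1,3,5-tris(methoxymethoxy)benzene | COCOc1cc(OCOC)c(C[C@H](OCOC)COCc2ccccc2)c(OCOC)c1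
F6 | step 6 | (2S)-2-(methoxymethoxy)-3-[2,4,6-tris(methoxymethoxy)phenyl]propan-1-ol | COCOc1cc(OCOC)c(C[C@H](OCOC)CO)c(OCOC)c1
F0 | step 11 | none | none
A1 | alternative 1 | (2R,3S)-3,5,7-tris(benzyloxy)-2-[2-bromo-4,5-bis(benzyloxy)phenyl]chroman | C(c1ccccc1)Oc1cc(OCc3ccccc3)c2c(c1)O[C@H](c1cc(OCc3ccccc3)c(OCc3ccccc3)cc1Br)[C@@H](OCc1ccccc1)C2
A2 | alternative 1 | (2R,3S)-3,5,7-tris(benzyloxy)-2-[3,4-bis(benzyloxy)phenyl]-8-(4,4,5,5-tetramethyl-1,3,2-dioxaborolan-2-yl)chroman | CC1(C)OB(OC1(C)C)c1c(OCc3ccccc3)cc(OCc3ccccc3)c2c1O[C@H](c1ccc(OCc3ccccc3)c(OCc3ccccc3)c1)[C@@H](OCc1ccccc1)C2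
A3 | alternative 1 | deca-O-benzyl-(+)-catechin-(6'→8)-(+)-catechin | C(c1ccccc1)Oc1cc(OCc3ccccc3)c2c(c1)O[C@H](c1cc(OCc3ccccc3)c(OCc3ccccc3)cc1-c1c(OCc3ccccc3)cc(OCc3ccccc3)c3c1O[C@H](c1ccc(OCc4ccccc4)c(OCc4ccccc4)c1)[C@@H](OCc1ccccc1)C3)[C@@H](OCc1ccccc1)C2
A4 | alternative 2 | 4-[(2R,3S)-3,5,7-trihydroxychroman-2-yl]cyclohexa-3,5-diene-1,2-dione (ring-B ortho-quinone of catechin) | Oc1cc(O)c2c(c1)O[C@H](C1=CC(=O)C(=O)C=C1)[C@@H](O)C2
A5 | alternative 3 | (2R,3S)-3,5-bis(benzyloxy)-2-[3,4-bis(benzyloxy)phenyl]chroman-7-yl 2-bromo-4,5-bis(benzyloxy)benzoate | O=C(Oc1cc(OCc3ccccc3)c2c(c1)O[C@H](c1ccc(OCc3ccccc3)c(OCc3ccccc3)c1)[C@@H](OCc1ccccc1)C2)c1cc(OCc2ccccc2)c(OCc2ccccc2)cc1Br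
A6 | alternative 3 | biaryl lactone with the bridge C1'–C(=O)–O7 and the bond C6'–C8 (6H-benzo[c]chromen-6-one fused to rings D and F) | O=C1Oc2cc(OCc4ccccc4)c3c(c2-c2cc(OCc4ccccc4)c(OCc4ccccc4)cc12)O[C@H](c1ccc(OCc4ccccc4)c(OCc4ccccc4)c1)[C@@H](OCc1ccccc1)C3
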